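**Plan**
- Cuts: first the ω-benzoate C–O bond (back to a silyl ether). Then the pyranone ring at C4a–C4, C4–C3 and O1–C2 together. Last, the C1'–Cα bond between the C15 chain and a malonate carbon.
- Enabling feature: C4 of the pyranone ring is a lone carbonyl-level carbon between aryl carbon C4a and C3, and C3–C2(=O)–O1 is a malonate ester residue on a phenol oxygen. C4 can therefore be CO, the benzene ring with O1 an ortho-iodophenol, and C2/C3 a malonate half-ester that already carries the chain.
- Forward: ω-oxidation of farnesyl acetate, silylation, deacetylation, bromination, malonate alkylation (chain joined to the future C3), half-saponification.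
- The benzene ring is bought. The pyranone ring is the only ring made and closes in the carbonylative three-component step; desilylation and benzoylation finish the route.
- Stereochemistry: there are no stereocentres. 2'E and 6'E come with (2E,6E)-farnesyl acetate, 10'E comes from the E-selective SeO2 oxidation, and no later step touches an alkene.

Key step: step 7

Assumption: (2E,6E)-farnesyl acetate is bought as the single geometric isomer, and the malonate α-carbon is racemic or labile wherever it is sp3 and ends as the sp2 carbon C3, so it is drawn without configuration.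

Step 1
Reactants: 1 (2E,6E)-farnesyl acetate, i.e. (2E,6E)-3,7,11-trimethyldodeca-2,6,10-trien-1-yl acetate
Product: 2 (2E,6E,10E)-12-hydroxy-3,7,11-trimethyldodeca-2,6,10-trien-1-yl acetate
Conditions: SeO2 (0.1 equiv), t-BuOOH (2.5 equiv), salicylic acid (0.1 equiv), CH2Cl2, 0 °C → rt, stopped at partial conversion
Reagents that add atoms: tert-butyl hydroperoxide, CC(C)(C)OO (its oxygen is relayed through catalytic SeO2, O=[Se]=O)
Why: This catalytic Riley-type allylic oxidation (ene reaction of SeO2, then a [2,3]-sigmatropic shift) should attack the terminal, least hindered trisubstituted alkene, the 2,3-alkene being deactivated by the allylic acetate, and its cyclic transition states put oxygen on the methyl group trans to the chain, which sets 10E.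

Step 2
Reactants: 2 (2E,6E,10E)-12-hydroxy-3,7,11-trimethyldodeca-2,6,10-trien-1-yl acetate
Product: 3 (2E,6E,10E)-12-(tert-butyldimethylsilyloxy)-3,7,11-trimethyldodeca-2,6,10-trien-1-yl acetate
Conditions: TBSCl, imidazole, CH2Cl2, 0 °C → rt
Reagents that add atoms: tert-butyldimethylsilyl chloride, CC(C)(C)[Si](C)(C)Cl
Why: This is an imidazole-promoted silylation of a primary allylic alcohol, and the silyl ether is chosen because it survives the basic steps ahead and cannot ionise on zerovalent palladium in step 7.

Step 3
Reactants: 3 (2E,6E,10E)-12-(tert-butyldimethylsilyloxy)-3,7,11-trimethyldodeca-2,6,10-trien-1-yl acetate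
Product: 4 (2E,6E,10E)-12-(tert-butyldimethylsilyloxy)-3,7,11-trimethyldodeca-2,6,10-trien-1-ol
Conditions: K2CO3 (0.2 equiv), MeOH, 0 °C → rt
Reagents that add atoms: none
Why: Base-catalysed transesterification (Zemplén-type methanolysis) should remove the acetate while the silyl ether and the alkenes stay inert.

Step 4
Reactants: 4 (2E,6E,10E)-12-(tert-butyldimethylsilyloxy)-3,7,11-trimethyldodeca-2,6,10-trien-1-ol
Product: 5 (2E,6E,10E)-1-bromo-12-(tert-butyldimethylsilyloxy)-3,7,11-trimethyldodeca-2,6,10-triene
Conditions: CBr4, PPh3, CH2Cl2, −20 → 0 °C; pentane trituration, used without storage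
Reagents that add atoms: carbon tetrabromide, BrC(Br)(Br)Br
Why: In this Appel reaction bromide displaces the alkoxyphosphonium salt of the primary allylic alcohol by SN2 under neutral conditions, so the 2E-alkene and the silyl ether should be retained.

Step 5
Reactants: 5 (2E,6E,10E)-1-bromo-12-(tert-butyldimethylsilyloxy)-3,7,11-trimethyldodeca-2,6,10-triene; 6 diethyl malonate
Product: 8 diethyl 2-[(2E,6E,10E)-12-(tert-butyldimethylsilyloxy)-3,7,11-trimethyldodeca-2,6,10-trien-1-yl]malonate, via sodium diethyl malonate 7 (not isolated)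
Conditions: 6 (1.5 equiv), NaH (1.4 equiv), THF, 0 °C; then 5, 0 °C → rt
Reagents that add atoms: none
Why: In this malonic ester alkylation the soft enolate 7 should displace the primary allylic bromide by SN2 at C1 without allylic transposition, and its excess suppresses dialkylation.

Step 6
Reactants: 8 diethyl 2-[(2E,6E,10E)-12-(tert-butyldimethylsilyloxy)-3,7,11-trimethyldodeca-2,6,10-trien-1-yl]malonate
Product: 9 potassium 2-[(2E,6E,10E)-12-(tert-butyldimethylsilyloxy)-3,7,11-trimethyldodeca-2,6,10-trien-1-yl]-3-ethoxy-3-oxopropanoate (racemic)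
Conditions: KOH (1.0 equiv), EtOH, 0 °C → rt; concentrated, dried azeotropically with toluene
Reagents that add atoms: KOH, [K+].[OH-]
Why: In this monosaponification of a malonic diester with one equivalent of KOH the first carboxylate formed repels hydroxide from the neighbouring ester, ethanol as solvent rules out ester scrambling, and the silyl ether and the alkenes are inert to cold ethanolic KOH.

Step 7
Reactants: 9 potassium 2-[(2E,6E,10E)-12-(tert-butyldimethylsilyloxy)-3,7,11-trimethyldodeca-2,6,10-trien-1-yl]-3-ethoxy-3-oxopropanoate; 10 2-iodophenol; 11 carbon monoxide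
Product: 15 3-[(2E,6E,10E)-12-(tert-butyldimethylsilyloxy)-3,7,11-trimethyldodeca-2,6,10-trien-1-yl]-4-hydroxycoumarin, via magnesium enolate 12 (not isolated), via acylmalonate magnesium salt 13 (not isolated), via hydroxyaryl β-keto ester 14 (not isolated)
Conditions: 9 (1.2 equiv), MgCl2 (2.5 equiv), Et3N (4 equiv), THF, rt, 1 h; then Pd(OAc)2 (5 mol %), Xantphos (6 mol %), CO (1 atm), 60 °C, 10 added over 4 h; cold 0.5 M HCl wash
Reagents that add atoms: none
Why: Proposed new method: zerovalent palladium formed from Pd(OAc)2 and Xantphos should insert into the C–I bond of 10, CO 11 then inserts to give an aroyl complex of divalent palladium, and the chelated enolate 12 displaces iodide and is C-acylated by reductive elimination from the wide-bite-angle complex, which makes C4a–C4 and C4–C3. The quaternary acylmalonate 13 carries a carboxylate β to two carbonyl groups and should lose CO2 at the reaction temperature to give β-keto ester 14, whose ortho-phenoxide attacks the ethyl ester carbonyl in a 6-exo-trig lactonisation (O1–C2), and enolisation to the vinylogous acid makes the cascade irreversible. The closest known reaction type is the palladium-catalysed carbonylative acylation of malonate half-ester salts and ketone enolates with aryl halides (carbonylative α-arylation) to β-keto esters and 1,3-diketones, and what is new here is the free ortho-hydroxyl, the α-substituted nucleophile and the ring closure to a 4-hydroxycoumarin in the same flask. No stereocentre remains, because the α-carbon of 13 and 14 becomes sp2 C3, and the three isolated trisubstituted E-alkenes should neither insert into the aroyl–palladium bond nor isomerise in this amine-buffered medium. The selectivity needed is capture of the aroyl-palladium by enolate carbon rather than by the oxygen of a second phenoxide; it is secured by holding the phenoxide as its less nucleophilic magnesium salt (which can also bind 12 next to the aroyl carbon), by adding 10 slowly so that 12 is always in excess, and by the fact that intramolecular O-capture would need a four-membered lactone. The ω-oxygen is carried as a silyl ether because an allylic ester at that position would ionise on zerovalent palladium and be alkylated by 12.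

Step 8
Reactants: 15 3-[(2E,6E,10E)-12-(tert-butyldimethylsilyloxy)-3,7,11-trimethyldodeca-2,6,10-trien-1-yl]-4-hydroxycoumarin
Product: 16 4-hydroxy-3-[(2E,6E,10E)-12-hydroxy-3,7,11-trimethyldodeca-2,6,10-trien-1-yl]coumarin (E-ω-hydroxyferulenol)
Conditions: HF·pyridine, excess pyridine, THF, 0 °C → rt
Reagents that add atoms: none
Why: This fluoride-mediated desilylation is driven by the strong Si–F bond, and the pyridine buffer keeps the medium too weakly acidic for the 4-hydroxyl to add to the 2'-alkene or for the polyene to cyclise.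

Step 9
Reactants: 16 4-hydroxy-3-[(2E,6E,10E)-12-hydroxy-3,7,11-trimethyldodeca-2,6,10-trien-1-yl]coumarin
Product: 18 E-ω-benzoyloxyferulenol, i.e. (2E,6E,10E)-12-(4-hydroxy-2-oxo-2H-chromen-3-yl)-2,6,10-trimethyldodeca-2,6,10-trien-1-yl benzoate, via bis-benzoate 17 (not isolated)
Conditions: BzCl (2.5 equiv), pyridine, CH2Cl2, 0 °C → rt; then NH3 (7 M in MeOH), 0 °C; cold 0.5 M HCl wash
Reagents that add atoms: benzoyl chloride, O=C(Cl)c1ccccc1
Why: Exhaustive O-benzoylation (nucleophilic acyl substitution) is followed by chemoselective aminolysis, because the C4 enol benzoate of 17 is a vinylogous mixed anhydride with the stabilised 4-oxidocoumarin as leaving group, so cold ammonia should cleave it far faster than the ordinary primary allylic benzoate.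

**Compound list**
1 | (2E,6E)-farnesyl acetate | CC(C)=CCC/C(C)=C/CC/C(C)=C/COC(C)=O | starting material
2 | (2E,6E,10E)-12-hydroxy-3,7,11-trimethyldodeca-2,6,10-trien-1-yl acetate | C/C(=C\CC/C(C)=C/COC(C)=O)CC/C=C(\C)CO | intermediate
3 | (2E,6E,10E)-12-(tert-butyldimethylsilyloxy)-3,7,11-trimethyldodeca-2,6,10-trien-1-yl acetate | C/C(=C\CC/C(C)=C/COC(C)=O)CC/C=C(\C)CO[Si](C)(C)C(C)(C)C | intermediate
4 | (2E,6E,10E)-12-(tert-butyldimethylsilyloxy)-3,7,11-trimethyldodeca-2,6,10-trien-1-ol | C/C(=C\CC/C(C)=C/CO)CC/C=C(\C)CO[Si](C)(C)C(C)(C)C | intermediate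
5 | (2E,6E,10E)-1-bromo-12-(tert-butyldimethylsilyloxy)-3,7,11-trimethyldodeca-2,6,10-triene | C/C(=C\CC/C(C)=C/CBr)CC/C=C(\C)CO[Si](C)(C)C(C)(C)C | intermediate
6 | diethyl malonate | CCOC(=O)CC(=O)OCC | starting material
7 | sodium diethyl malonate (not isolated) | CCOC(=O)[CH-]C(=O)OCC.[Na+] | intermediate
8 | diethyl 2-[(2E,6E,10E)-12-(tert-butyldimethylsilyloxy)-3,7,11-trimethyldodeca-2,6,10-trien-1-yl]malonate | C/C(=C\CC/C(C)=C/CC(C(=O)OCC)C(=O)OCC)CC/C=C(\C)CO[Si](C)(C)C(C)(C)C | intermediate
9 | potassium 2-[(2E,6E,10E)-12-(tert-butyldimethylsilyloxy)-3,7,11-trimethyldodeca-2,6,10-trien-1-yl]-3-ethoxy-3-oxopropanoate (racemic) | C/C(=C\CC/C(C)=C/CC(C(=O)[O-])C(=O)OCC)CC/C=C(\C)CO[Si](C)(C)C(C)(C)C.[K+] | intermediate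
10 | 2-iodophenol | Oc1ccccc1I | starting material
11 | carbon monoxide | [C-]#[O+] | starting material
12 | magnesium enolate-carboxylate of the half-ester, chelated through the two anionic oxygens (not isolated) | C/C(=C\CC/C(C)=C/C/C(C(=O)[O-])=C(\OCC)[O-])CC/C=C(\C)CO[Si](C)(C)C(C)(C)C.[Mg+2] | intermediate
13 | magnesium salt (phenoxide and carboxylate) of 2-(ethoxycarbonyl)-2-(2-hydroxybenzoyl)-substituted (4E,8E,12E)-14-(tert-butyldimethylsilyloxy)-5,9,13-trimethyltetradeca-4,8,12-trienoic acid, racemic (not isolated) | C/C(=C\CC/C(C)=C/CC(C(=O)[O-])(C(=O)OCC)C(=O)c1ccccc1[O-])CC/C=C(\C)CO[Si](C)(C)C(C)(C)C.[Mg+2] | intermediate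
14 | ethyl (4E,8E,12E)-14-(tert-butyldimethylsilyloxy)-2-(2-hydroxybenzoyl)-5,9,13-trimethyltetradeca-4,8,12-trienoate, labile α-carbon (not isolated) | C/C(=C\CC/C(C)=C/CC(C(=O)OCC)C(=O)c1ccccc1O)CC/C=C(\C)CO[Si](C)(C)C(C)(C)C | intermediate
15 | 3-[(2E,6E,10E)-12-(tert-butyldimethylsilyloxy)-3,7,11-trimethyldodeca-2,6,10-trien-1-yl]-4-hydroxycoumarin | C/C(=C\CC/C(C)=C/Cc1c(O)c2ccccc2oc1=O)CC/C=C(\C)CO[Si](C)(C)C(C)(C)C | intermediate
16 | 4-hydroxy-3-[(2E,6E,10E)-12-hydroxy-3,7,11-trimethyldodeca-2,6,10-trien-1-yl]coumarin | C/C(=C\CC/C(C)=C/Cc1c(O)c2ccccc2oc1=O)CC/C=C(\C)CO | intermediate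
17 | (2E,6E,10E)-12-(4-benzoyloxy-2-oxo-2H-chromen-3-yl)-2,6,10-trimethyldodeca-2,6,10-trien-1-yl benzoate (not isolated) | C/C(=C\CC/C(C)=C/Cc1c(OC(=O)c3ccccc3)c2ccccc2oc1=O)CC/C=C(\C)COC(=O)c1ccccc1 | intermediate
18 | E-ω-benzoyloxyferulenol | C/C(=C\CC/C(C)=C/Cc1c(O)c2ccccc2oc1=O)CC/C=C(\C)COC(=O)c1ccccc1 | target

**Count**
Total steps: 9. Longest linear sequence: 9 steps (1 → 18).

**Steps most likely to fail**

Step 7. Three things may go wrong. The aroyl-palladium may be captured by phenoxide oxygen or by the oxygen of the product enolate instead of by carbon. Reductive elimination at the substituted malonate carbon may be slow. The half-ester may undergo protodecarboxylation before it is acylated. The fallback uses known chemistry and needs neither palladium nor CO. It sets out from 9. The same magnesium enolate (MgCl2, Et3N, THF/MeCN, 0 °C) is acylated with commercial 2-acetoxybenzoyl chloride in a Masamune–Brooks-type malonate acylation. Loss of CO2 should give ethyl (4E,8E,12E)-2-(2-acetoxybenzoyl)-14-(tert-butyldimethylsilyloxy)-5,9,13-trimethyltetradeca-4,8,12-trienoate F1. K2CO3 in MeOH then removes the aryl acetate, the freed phenoxide lactonises onto the ester, and the route is rejoined at 15.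

Step 1. The risks are incomplete site selectivity among the three alkenes and over-oxidation of the new alcohol. The fallback rebuilds the terminus by cleavage and olefination. It sets out from 1.
- Terminal-selective bromohydrin formation (NBS, THF/water, 0 °C) should give racemic (2E,6E)-10-bromo-11-hydroxy-3,7,11-trimethyldodeca-2,6-dien-1-yl acetate F2.
- DBU in toluene closes it, with the acetate kept, to racemic (2E,6E)-10,11-epoxy-3,7,11-trimethyldodeca-2,6-dien-1-yl acetate F3.
- H5IO6 in THF/water at 0 °C cleaves the epoxide to (2E,6E)-3,7-dimethyl-10-oxodeca-2,6-dien-1-yl acetate F4.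
- E-selective Wittig olefination with the stabilised ylide 2-(triphenylphosphoranylidene)propanal gives (2E,6E,10E)-3,7,11-trimethyl-12-oxododeca-2,6,10-trien-1-yl acetate F5.
- Luche reduction (NaBH4, CeCl3·7H2O, MeOH, 0 °C) leaves the acetate alone and rejoins the route at 2.

Step 6. The risks are over-hydrolysis to the dicarboxylate, incomplete conversion, and carry-over of water or diester into step 7, because the soap-like salt cannot be purified. The fallback buys the acid/ester differentiation instead of creating it by hydrolysis. It sets out from 5. The bromide is alkylated with the dianion of ethyl hydrogen malonate (LDA, 2.1 equiv, THF, −78 → 0 °C). After a cold citric acid quench this should give the chromatographable acid 2-[(2E,6E,10E)-12-(tert-butyldimethylsilyloxy)-3,7,11-trimethyldodeca-2,6,10-trien-1-yl]-3-ethoxy-3-oxopropanoic acid F6. One equivalent of KOt-Bu in THF at 0 °C converts it into the dry salt, and the route is rejoined at 9, bypassing 8.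

**Further compounds**
F1 | step 7 | ethyl (4E,8E,12E)-2-(2-acetoxybenzoyl)-14-(tert-butyldimethylsilyloxy)-5,9,13-trimethyltetradeca-4,8,12-trienoate | C/C(=C\CC/C(C)=C/CC(C(=O)OCC)C(=O)c1ccccc1OC(C)=O)CC/C=C(\C)CO[Si](C)(C)C(C)(C)C
F2 | step 1 | (2E,6E)-10-bromo-11-hydroxy-3,7,11-trimethyldodeca-2,6-dien-1-yl acetate (racemic) | CC(C)(O)C(Br)CC/C(C)=C/CC/C(C)=C/COC(C)=O
F3 | step 1 | (2E,6E)-10,11-epoxy-3,7,11-trimethyldodeca-2,6-dien-1-yl acetate (racemic) | CC1(C)OC1CC/C(C)=C/CC/C(C)=C/COC(C)=O
F4 | step 1 | (2E,6E)-3,7-dimethyl-10-oxodeca-2,6-dien-1-yl acetate | O=CCC/C(C)=C/CC/C(C)=C/COC(C)=O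
F5 | step 1 | (2E,6E,10E)-3,7,11-trimethyl-12-oxododeca-2,6,10-trien-1-yl acetate | C/C(=C\CC/C(C)=C/COC(C)=O)CC/C=C(\C)C=O
F6 | step 6 | 2-[(2E,6E,10E)-12-(tert-butyldimethylsilyloxy)-3,7,11-trimethyldodeca-2,6,10-trien-1-yl]-3-ethoxy-3-oxopropanoic acid (racemic) | C/C(=C\CC/C(C)=C/CC(C(=O)O)C(=O)OCC)CC/C=C(\C)CO[Si](C)(C)C(C)(C)C
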